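**Plan**

1. The target is read as a (7S,8R,7′S,8′R) exo,exo-diaryl furofuran (a 3,7-dioxabicyclo[3.3.0]octane; lignan numbering: C7/C7′ benzylic, C8/C8′ ring fusion, C9/C9′ CH2O). Its C7 aryl group is C5 of a cis-(2S,3S)-2-guaiacyl-3-hydroxymethyl-7-methoxy-2,3-dihydrobenzofuran and its C7′ aryl group is syringyl.
2. Retrosynthetic cuts, in order: dihydrobenzofuran C2–C3 (carbenoid C–H insertion); aryl–CH2CO2Me and ArO–CH2Ar; both furofuran bonds C7–O and C7′–O; C7–C8 (lactone alkylation); C7′=C8′ (Stobbe condensation).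
3. Enabling feature: C7 and C7′ are each para to a phenolic oxygen on their arene and each lies 1,4 to a hydroxymethyl oxygen (O9′ and O9) across the C8–C8′ bond. The bicycle is therefore a (2R,3R)-2,3-dibenzylbutane-1,4-diol oxidised twice at its benzylic CH2 groups. A bromine ortho to one phenol is carried through as the later coupling handle and as a blocking, deactivating group.
4. Forward order: Stobbe half-ester, β-benzyl lactone, trans-dibenzyl lactone, diol; both tetrahydrofuran rings close in one oxidation; the guaiacyl unit is attached as a benzyl ether; the dihydrobenzofuran ring closes last.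
5. Stereochemistry: C8′ by asymmetric hydrogenation, C8 by trans alkylation, C7 and C7′ relayed from C8/C8′ in the double cyclisation, C2/C3 by a chiral rhodium carboxylate catalyst (cis is the kinetic insertion product).

Key step: step 11

Assumption: (4S,5S)-MOD-DIOP is taken to deliver the R half-ester and Rh2(R-PTTL)4 the (2S,3R) cis ester; if a trial on a simple model shows the opposite sense for either, the mirror-image ligand is used and nothing else changes.

**Route**

Step 1
Reactants: 1 syringaldehyde
Product: 2 3,5-dimethoxy-4-(methoxymethoxy)benzaldehyde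
Conditions: MOMCl, i-Pr2NEt, CH2Cl2, 0 °C → rt
Reagents that add atoms: chloromethyl methyl ether (MOMCl), COCCl
Why: Williamson-type O-alkylation masks the phenol, which as a phenoxide would deactivate the aldehyde in the Stobbe condensation, as an acetal that survives every basic and hydridic step up to step 10.

Step 2
Reactants: 2 3,5-dimethoxy-4-(methoxymethoxy)benzaldehyde; 3 dimethyl succinate
Product: 4 (E)-4-[3,5-dimethoxy-4-(methoxymethoxy)phenyl]-3-(methoxycarbonyl)but-3-enoic acid
Conditions: NaOMe, MeOH, reflux; then cold 1 M HCl to pH 3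
Reagents that add atoms: none
Why: Stobbe condensation (aldol addition, lactonisation, E1cB opening) should give the half-ester with the free acid on the CH2 arm and the thermodynamically preferred E alkene, as is usual for electron-rich benzaldehydes.

Step 3
Reactants: 4 (E)-4-[3,5-dimethoxy-4-(methoxymethoxy)phenyl]-3-(methoxycarbonyl)but-3-enoic acid
Product: 5 (R)-4-[3,5-dimethoxy-4-(methoxymethoxy)phenyl]-3-(methoxycarbonyl)butanoic acid
Conditions: H2 (1 atm), [Rh(cod)2]BF4 (0.5 mol%), (4S,5S)-MOD-DIOP, Et3N (1 equiv), MeOH, 30 °C; then cold 1 M HCl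
Reagents that add atoms: none
Why: Rhodium-catalysed asymmetric hydrogenation of an itaconate-type half-ester, in which the carboxylate binds the cationic metal and the C2-symmetric bisphosphine selects the alkene face, sets C8′ as R on a substrate class for which this ligand family is established.

Step 4
Reactants: 5 (R)-4-[3,5-dimethoxy-4-(methoxymethoxy)phenyl]-3-(methoxycarbonyl)butanoic acid
Product: 7 (R)-4-[3,5-dimethoxy-4-(methoxymethoxy)benzyl]dihydrofuran-2(3H)-one, via hydroxy acid 6 (not isolated)
Conditions: KOH (1 equiv), EtOH; CaCl2, NaBH4, EtOH, −10 °C → rt; then 1 M HCl to pH 2–3, rt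
Reagents that add atoms: none
Why: Chemoselective Ca(BH4)2 reduction of the methyl ester beside the potassium carboxylate, followed by acid-promoted lactonisation, should give the β-benzyl-γ-butyrolactone under conditions too weakly basic to epimerise the α-stereocentre.

Step 5
Reactants: 8 5-bromovanillin
Product: 9 3-bromo-5-methoxy-4-(methoxymethoxy)benzaldehyde
Conditions: MOMCl, i-Pr2NEt, CH2Cl2, 0 °C → rt
Reagents that add atoms: chloromethyl methyl ether (MOMCl), COCCl
Why: Williamson-type MOM protection of the acidic bromophenol gives the same acid-labile group as on the syringyl unit, so that both phenols are released together in step 10 without touching the aryl bromide.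

Step 6
Reactants: 9 3-bromo-5-methoxy-4-(methoxymethoxy)benzaldehyde
Product: 10 [3-bromo-5-methoxy-4-(methoxymethoxy)phenyl]methanol
Conditions: NaBH4, MeOH, 0 °C
Reagents that add atoms: none
Why: Borohydride reduction of an aromatic aldehyde to the benzylic alcohol leaves the aryl bromide and the acetal untouched.

Step 7
Reactants: 10 [3-bromo-5-methoxy-4-(methoxymethoxy)phenyl]methanol
Product: 11 1-bromo-5-(bromomethyl)-3-methoxy-2-(methoxymethoxy)benzene
Conditions: CBr4, PPh3, CH2Cl2, 0 °C
Reagents that add atoms: carbon tetrabromide, BrC(Br)(Br)Br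
Why: The Appel reaction converts the benzylic alcohol into the bromide under neutral conditions that spare the MOM ether.

Step 8
Reactants: 7 (R)-4-[3,5-dimethoxy-4-(methoxymethoxy)benzyl]dihydrofuran-2(3H)-one; 11 1-bromo-5-(bromomethyl)-3-methoxy-2-(methoxymethoxy)benzene
Product: 12 (3R,4R)-3-[3-bromo-5-methoxy-4-(methoxymethoxy)benzyl]-4-[3,5-dimethoxy-4-(methoxymethoxy)benzyl]dihydrofuran-2(3H)-one
Conditions: LiN(SiMe3)2, THF, −78 °C; then 11, DMPU, −78 → −30 °C
Reagents that add atoms: none
Why: Lactone enolate alkylation, in which the benzylic bromide approaches the face anti to the β-benzyl group, sets C8 trans to C8′ by substrate control and is the standard entry to trans-dibenzylbutyrolactones.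

Step 9
Reactants: 12 (3R,4R)-3-[3-bromo-5-methoxy-4-(methoxymethoxy)benzyl]-4-[3,5-dimethoxy-4-(methoxymethoxy)benzyl]dihydrofuran-2(3H)-one
Product: 13 (2R,3R)-2-[3-bromo-5-methoxy-4-(methoxymethoxy)benzyl]-3-[3,5-dimethoxy-4-(methoxymethoxy)benzyl]butane-1,4-diol
Conditions: LiAlH4, THF, 0 °C
Reagents that add atoms: none
Why: Hydride reduction of the lactone to the 1,4-diol is fast at 0 °C, where the aryl bromide is inert, and removes the only carbonyl that could epimerise C8.

Step 10
Reactants: 13 (2R,3R)-2-[3-bromo-5-methoxy-4-(methoxymethoxy)benzyl]-3-[3,5-dimethoxy-4-(methoxymethoxy)benzyl]butane-1,4-diol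
Product: 14 (2R,3R)-2-(3-bromo-4-hydroxy-5-methoxybenzyl)-3-(4-hydroxy-3,5-dimethoxybenzyl)butane-1,4-diol
Conditions: 3 M HCl, MeOH, 40 °C
Reagents that add atoms: none
Why: Acid-catalysed acetal exchange with methanol removes both MOM groups and frees the two para-phenols that the oxidation needs, while the saturated diol is inert under these conditions.

Step 11
Reactants: 14 (2R,3R)-2-(3-bromo-4-hydroxy-5-methoxybenzyl)-3-(4-hydroxy-3,5-dimethoxybenzyl)butane-1,4-diol
Product: 18 (1S,3aR,4S,6aR)-1-(3-bromo-4-hydroxy-5-methoxyphenyl)-4-(4-hydroxy-3,5-dimethoxyphenyl)tetrahydro-1H,3H-furo[3,4-c]furan, via syringyl quinone methide 15 (not isolated), via monocyclic tetrahydrofuran 16 (not isolated), via bromoguaiacyl quinone methide 17 (not isolated)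
Conditions: DDQ (2.1 equiv, two portions), CH2Cl2–1,4-dioxane (3:1), 0.01 M, 0 °C → rt
Reagents that add atoms: none
Why: Proposed new method: DDQ oxidises the more electron-rich syringyl phenol with loss of the para-benzylic C7′ hydrogen to give quinone methide 15, the C9 hydroxyl adds to C7′ and the phenol is restored (16), and a second equivalent repeats the sequence on the bromoguaiacyl ring through 17 with O9′ adding to C7. The closest known reaction type is the single DDQ or enzymatic quinone-methide cyclisation of a dibenzylbutanediol to a 7,9′-epoxylignan, here asked to run twice in one flask. Each tetrahydrofuran ring closes 5-exo-trig by intramolecular oxa-1,6-conjugate addition (O9 to C7′, then O9′ to C7). C7′ is controlled by C8′, the oxygen adding to the methide face that places the aryl group trans to C9′, and C7 is controlled by C8 and by the ring already formed, since the second closure can only give the cis-fused bicycle and puts the aryl group on its convex face; C8 and C8′ are not touched. The step needs oxygen capture to beat Friedel–Crafts capture and phenoxyl coupling: the hydroxyl is held five atoms from the methide carbon, no Lewis acid is present, the bromine lowers the π-nucleophilicity of its ring, and both phenols are flanked on both sides (OMe/OMe and OMe/Br) so that ortho coupling is blocked. Over-oxidation of the new para-hydroxybenzylic ethers is limited by using just over two equivalents of DDQ in portions at high dilution.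

Step 12
Reactants: 19 vanillin
Product: 20 3-methoxy-4-(triisopropylsilyloxy)benzaldehyde
Conditions: TIPSCl, imidazole, DMF, rt
Reagents that add atoms: triisopropylsilyl chloride (TIPSCl), CC(C)[Si](Cl)(C(C)C)C(C)C
Why: Silylation of the phenol gives a bulky aryl silyl ether that should survive carbonate, zinc enolate, amidine base and carbenoid conditions and fall to fluoride at the end.

Step 13
Reactants: 20 3-methoxy-4-(triisopropylsilyloxy)benzaldehyde
Product: 21 [3-methoxy-4-(triisopropylsilyloxy)phenyl]methanol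
Conditions: NaBH4, MeOH, 0 °C
Reagents that add atoms: none
Why: Borohydride reduction of the aldehyde gives the benzylic alcohol without affecting the aryl silyl ether.

Step 14
Reactants: 21 [3-methoxy-4-(triisopropylsilyloxy)phenyl]methanol
Product: 22 4-(bromomethyl)-2-methoxy-1-(triisopropylsilyloxy)benzene
Conditions: CBr4, PPh3, CH2Cl2, 0 °C; used at once
Reagents that add atoms: carbon tetrabromide, BrC(Br)(Br)Br
Why: The Appel reaction gives the electron-rich benzylic bromide under neutral conditions, and immediate use avoids its ionisation on storage.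

Step 15
Reactants: 18 furofuran bis-phenol; 22 4-(bromomethyl)-2-methoxy-1-(triisopropylsilyloxy)benzene
Product: 23 furofuran whose C7 aryl is 3-bromo-5-methoxy-4-{[3-methoxy-4-(triisopropylsilyloxy)benzyl]oxy}phenyl and whose C7′ aryl is still 4-hydroxy-3,5-dimethoxyphenyl
Conditions: K2CO3 (1.05 equiv), DMF, 0 °C → rt
Reagents that add atoms: none
Why: Williamson ether synthesis under base-limited conditions should alkylate the ortho-bromophenol, which is more acidic than the syringol by more than one pKa unit and is therefore the phenoxide mainly present.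

Step 16
Reactants: 23 mono-benzylated furofuran with free syringol
Product: 24 furofuran whose C7 aryl is 3-bromo-5-methoxy-4-{[3-methoxy-4-(triisopropylsilyloxy)benzyl]oxy}phenyl and whose C7′ aryl is 3,5-dimethoxy-4-(triisopropylsilyloxy)phenyl
Conditions: TIPSCl, imidazole, DMAP (cat.), DMF, 40 °C
Reagents that add atoms: triisopropylsilyl chloride (TIPSCl), CC(C)[Si](Cl)(C(C)C)C(C)C
Why: Silylation of the remaining phenol removes the last O–H bond, which would otherwise quench the zinc enolate and capture the carbenoid by O–H insertion.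

Step 17
Reactants: 24 bis-silylated aryl bromide
Product: 25 methyl arylacetate (CH2CO2Me in place of Br in 24)
Conditions: BrZnCH2CO2Me (from methyl bromoacetate and Zn dust, THF), Pd2(dba)3 (2.5 mol%), XPhos (10 mol%), THF, 60 °C
Reagents that add atoms: methyl bromozincacetate (Reformatsky reagent), COC(=O)C[Zn]Br
Why: Negishi-type coupling of a Reformatsky reagent (palladium-catalysed α-arylation of an acetate zinc enolate) uses a neutral nucleophile that tolerates the silyl and benzylic ethers, and the bulky biarylphosphine allows oxidative addition into the ortho-alkoxy aryl bromide.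

Step 18
Reactants: 25 methyl arylacetate
Product: 26 methyl aryldiazoacetate (C(=N2)CO2Me in place of CH2CO2Me in 25)
Conditions: p-ABSA, DBU, MeCN, 0 °C → rt
Reagents that add atoms: 4-acetamidobenzenesulfonyl azide (p-ABSA), CC(=O)Nc1ccc(cc1)S(=O)(=O)N=[N+]=[N-]
Why: Regitz diazo transfer to the benzylic ester is the standard preparation of aryldiazoacetates, the donor/acceptor carbene precursors.

Step 19
Reactants: 26 methyl aryldiazoacetate
Product: 27 methyl (2S,3R)-cis-7-methoxy-2-[3-methoxy-4-(triisopropylsilyloxy)phenyl]-5-(furofuranyl)-2,3-dihydrobenzofuran-3-carboxylate, the furofuran unchanged with 3,5-dimethoxy-4-(triisopropylsilyloxy)phenyl at C7′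
Conditions: Rh2(R-PTTL)4 (dirhodium tetrakis[N-phthaloyl-(R)-tert-leucinate], 2 mol%), toluene, −60 °C
Reagents that add atoms: none
Why: Intramolecular 1,5 C–H insertion of a donor/acceptor rhodium carbenoid into the benzylic ether C–H bond gives the cis-2-aryl-3-carboxylate kinetically, and the chiral carboxylate ligands choose between the diastereotopic benzylic hydrogens, so that C2 and C3 are set together under catalyst control as established for ortho-benzyloxyaryl diazoacetates with this catalyst family.

Step 20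
Reactants: 27 cis ester
Product: 28 bis-silyl ether of the target, (2S,3S)-cis-3-hydroxymethyl
Conditions: i-Bu2AlH, CH2Cl2, −78 °C; aq. potassium sodium tartrate
Reagents that add atoms: none
Why: Aluminium hydride reduction of the methyl ester under non-basic, low-temperature conditions does not enolise C3, so the cis relationship is kept (the C3 descriptor changes from R to S only through the priority rules).

Step 21
Reactants: 28 bis-silyl ether of the target
Product: 29 CNP0126146.1 (target)
Conditions: Bu4NF, AcOH, THF, 0 °C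
Reagents that add atoms: none
Why: Fluoride-induced cleavage of both aryl silyl ethers, buffered with acetic acid, avoids a free phenoxide that could open the para-hydroxybenzylic ethers through a quinone methide and scramble C2, C7 or C7′.

**Compound list**

1 | syringaldehyde (4-hydroxy-3,5-dimethoxybenzaldehyde) | COc1cc(C=O)cc(OC)c1O | starting material
2 | 3,5-dimethoxy-4-(methoxymethoxy)benzaldehyde | COCOc1c(OC)cc(C=O)cc1OC | intermediate
3 | dimethyl succinate | COC(=O)CCC(=O)OC | starting material
4 | (E)-4-[3,5-dimethoxy-4-(methoxymethoxy)phenyl]-3-(methoxycarbonyl)but-3-enoic acid | COCOc1c(OC)cc(/C=C(\CC(=O)O)C(=O)OC)cc1OC | intermediate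
5 | (R)-4-[3,5-dimethoxy-4-(methoxymethoxy)phenyl]-3-(methoxycarbonyl)butanoic acid | COCOc1c(OC)cc(C[C@H](CC(=O)O)C(=O)OC)cc1OC | intermediate
6 | (R)-4-[3,5-dimethoxy-4-(methoxymethoxy)phenyl]-3-(hydroxymethyl)butanoic acid (not isolated) | COCOc1c(OC)cc(C[C@H](CC(=O)O)CO)cc1OC | intermediate
7 | (R)-4-[3,5-dimethoxy-4-(methoxymethoxy)benzyl]dihydrofuran-2(3H)-one | O=C1C[C@@H](Cc2cc(OC)c(OCOC)c(OC)c2)CO1 | intermediate
8 | 5-bromovanillin (3-bromo-4-hydroxy-5-methoxybenzaldehyde) | COc1cc(C=O)cc(Br)c1O | starting material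
9 | 3-bromo-5-methoxy-4-(methoxymethoxy)benzaldehyde | COCOc1c(Br)cc(C=O)cc1OC | intermediate
10 | [3-bromo-5-methoxy-4-(methoxymethoxy)phenyl]methanol | COCOc1c(Br)cc(CO)cc1OC | intermediate
11 | 1-bromo-5-(bromomethyl)-3-methoxy-2-(methoxymethoxy)benzene | COCOc1c(Br)cc(CBr)cc1OC | intermediate
12 | (3R,4R)-3-[3-bromo-5-methoxy-4-(methoxymethoxy)benzyl]-4-[3,5-dimethoxy-4-(methoxymethoxy)benzyl]dihydrofuran-2(3H)-one (trans) | O=C1OC[C@H](Cc2cc(OC)c(OCOC)c(OC)c2)[C@H]1Cc1cc(OC)c(OCOC)c(Br)c1 | intermediate
13 | (2R,3R)-2-[3-bromo-5-methoxy-4-(methoxymethoxy)benzyl]-3-[3,5-dimethoxy-4-(methoxymethoxy)benzyl]butane-1,4-diol | OC[C@H](Cc1cc(OC)c(OCOC)c(Br)c1)[C@H](CO)Cc1cc(OC)c(OCOC)c(OC)c1 | intermediate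
14 | (2R,3R)-2-(3-bromo-4-hydroxy-5-methoxybenzyl)-3-(4-hydroxy-3,5-dimethoxybenzyl)butane-1,4-diol | OC[C@H](Cc1cc(OC)c(O)c(Br)c1)[C@H](CO)Cc1cc(OC)c(O)c(OC)c1 | intermediate
15 | syringyl para-quinone methide of 14 (C7′=C1′ exocyclic alkene on a 2,6-dimethoxycyclohexa-2,5-dienone; C8 and C8′ unchanged; not isolated) | OC[C@H](Cc1cc(OC)c(O)c(Br)c1)[C@H](CO)C=C1C=C(OC)C(=O)C(OC)=C1 | intermediate
16 | (2S,3R,4R)-4-(3-bromo-4-hydroxy-5-methoxybenzyl)-2-(4-hydroxy-3,5-dimethoxyphenyl)-3-(hydroxymethyl)tetrahydrofuran (not isolated) | OC[C@H]1[C@@H](Cc2cc(OC)c(O)c(Br)c2)CO[C@@H]1c1cc(OC)c(O)c(OC)c1 | intermediate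
17 | bromoguaiacyl para-quinone methide of 16 (C7=C1 exocyclic alkene on a 2-bromo-6-methoxycyclohexa-2,5-dienone, either alkene geometry; ring stereocentres as in 16; not isolated) | OC[C@H]1[C@@H](C=C2C=C(OC)C(=O)C(Br)=C2)CO[C@@H]1c1cc(OC)c(O)c(OC)c1 | intermediate
18 | (1S,3aR,4S,6aR)-1-(3-bromo-4-hydroxy-5-methoxyphenyl)-4-(4-hydroxy-3,5-dimethoxyphenyl)tetrahydro-1H,3H-furo[3,4-c]furan (lignan descriptors 7S,8R,7′S,8′R; both aryl groups exo) | COc1cc([C@H]2OC[C@H]3[C@@H]2CO[C@@H]3c2cc(OC)c(O)c(OC)c2)cc(Br)c1O | intermediate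
19 | vanillin (4-hydroxy-3-methoxybenzaldehyde) | COc1cc(C=O)ccc1O | starting material
20 | 3-methoxy-4-(triisopropylsilyloxy)benzaldehyde | COc1cc(C=O)ccc1O[Si](C(C)C)(C(C)C)C(C)C | intermediate
21 | [3-methoxy-4-(triisopropylsilyloxy)phenyl]methanol | COc1cc(CO)ccc1O[Si](C(C)C)(C(C)C)C(C)C | intermediate
22 | 4-(bromomethyl)-2-methoxy-1-(triisopropylsilyloxy)benzene | COc1cc(CBr)ccc1O[Si](C(C)C)(C(C)C)C(C)C | intermediate
23 | furofuran 18 with the bromophenol oxygen carrying a 3-methoxy-4-(triisopropylsilyloxy)benzyl group; syringol free; (7S,8R,7′S,8′R) | COc1cc([C@H]2OC[C@H]3[C@@H]2CO[C@@H]3c2cc(OC)c(O)c(OC)c2)cc(Br)c1OCc1ccc(O[Si](C(C)C)(C(C)C)C(C)C)c(OC)c1 | intermediate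
24 | triisopropylsilyl ether of 23 at the syringol oxygen; (7S,8R,7′S,8′R) | COc1cc([C@H]2OC[C@H]3[C@@H]2CO[C@@H]3c2cc(OC)c(O[Si](C(C)C)(C(C)C)C(C)C)c(OC)c2)cc(Br)c1OCc1ccc(O[Si](C(C)C)(C(C)C)C(C)C)c(OC)c1 | intermediate
25 | methyl 2-aryl-acetate from 24 (CH2CO2Me in place of Br); (7S,8R,7′S,8′R) | COc1cc([C@H]2OC[C@H]3[C@@H]2CO[C@@H]3c2cc(OC)c(O[Si](C(C)C)(C(C)C)C(C)C)c(OC)c2)cc(CC(=O)OC)c1OCc1ccc(O[Si](C(C)C)(C(C)C)C(C)C)c(OC)c1 | intermediate
26 | methyl 2-aryl-2-diazoacetate from 25; (7S,8R,7′S,8′R) | COc1cc([C@H]2OC[C@H]3[C@@H]2CO[C@@H]3c2cc(OC)c(O[Si](C(C)C)(C(C)C)C(C)C)c(OC)c2)cc(C(=[N+]=[N-])C(=O)OC)c1OCc1ccc(O[Si](C(C)C)(C(C)C)C(C)C)c(OC)c1 | intermediate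
27 | methyl (2S,3R)-cis-7-methoxy-2-[3-methoxy-4-(triisopropylsilyloxy)phenyl]-2,3-dihydrobenzofuran-3-carboxylate carrying at C5 the (7S,8R,7′S,8′R) furofuran with 3,5-dimethoxy-4-(triisopropylsilyloxy)phenyl at C7′ | COc1cc([C@H]2Oc3c(OC)cc([C@H]4OC[C@H]5[C@@H]4CO[C@@H]5c4cc(OC)c(O[Si](C(C)C)(C(C)C)C(C)C)c(OC)c4)cc3[C@H]2C(=O)OC)ccc1O[Si](C(C)C)(C(C)C)C(C)C | intermediate
28 | (2S,3S)-cis-3-hydroxymethyl analogue of 27 (bis-triisopropylsilyl ether of the target) | COc1cc([C@H]2Oc3c(OC)cc([C@H]4OC[C@H]5[C@@H]4CO[C@@H]5c4cc(OC)c(O[Si](C(C)C)(C(C)C)C(C)C)c(OC)c4)cc3[C@H]2CO)ccc1O[Si](C(C)C)(C(C)C)C(C)C | intermediate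
29 | CNP0126146.1: cis-(2S,3S)-dihydrobenzofuran, (7S,8R,7′S,8′R)-furofuran | COc1cc([C@H]2Oc3c(OC)cc([C@H]4OC[C@H]5[C@@H]4CO[C@@H]5c4cc(OC)c(O)c(OC)c4)cc3[C@H]2CO)ccc1O | target

**Step count and risks**

Total: 21 steps. Longest linear sequence: 15 steps (1–4, 8–11, 15–21, from syringaldehyde).

Most likely to fail:

Step 11 (double quinone-methide cyclisation). The first-formed para-hydroxybenzylic ether may be re-oxidised faster than the second, less electron-rich ring is oxidised, which would open the ring to an aryl ketone. The first methide may also be captured by the other arene to give an aryltetralin, or the cascade may stall after one ring. The fallback forms the two benzylic C–O bonds one at a time with known reactions. It sets out from lactone 7 and aldehyde 9 and rejoins the route at 18. Aldol addition of the lithium enolate of 7 (LiN(SiMe3)2, THF, −78 °C) to 9 gives the trans aldol adduct F1 as carbinol epimers, both usable. LiAlH4 gives the triol F2. Camphorsulfonic acid in CH2Cl2 ionises the benzylic alcohol, and O9′ closes the first ring to the 7,8-trans 2-aryltetrahydrofuran F3. HCl in MeOH removes the MOM groups to give the bis-phenol F4. One equivalent of DDQ then performs a single quinone-methide cyclisation on the more electron-rich syringyl ring, which closes the second ring to 18.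

Step 19 (carbenoid C–H insertion). The cis preference may be insufficient, the cis ester may epimerise at C3 during isolation, or facial control at C2 may be incomplete in this crowded substrate. The fallback sets out from 26 and rejoins at 27. The insertion is run for control of C2 only. The crude ester mixture is equilibrated at C3 with catalytic t-BuOK in THF–t-BuOH at 0 °C to converge on the trans ester F7. At this stage any C2 epimer is a diastereomer, because of the four furofuran centres, and can be removed by chromatography. F7 is then enolised with LiN(i-Pr)2 at −78 °C and protonated kinetically with 2,6-di-tert-butylphenol from the face anti to the C2 aryl group, which returns the cis ester 27.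

Step 15 (differentiation of the two phenols). Alkylation may also occur on the syringol oxygen or on both phenols, because the less acidic phenoxide is the better nucleophile. The fallback sets out from 18 and rejoins at 24, bypassing 23 and step 16. Both phenols are silylated (TIPSCl, imidazole, DMF) to the bis-silyl ether F5. K2CO3 (0.5 equiv) in MeOH–THF at 0 °C should cleave first the silyl ether of the more acidic bromophenol, which is the better leaving group, to give the mono-silyl ether F6 with only the bromophenol free. Alkylation of F6 with 22 (K2CO3, DMF) then gives 24 with no competing nucleophile.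

**Further compounds**

F1 | step 11 | (3S,4R)-3-{[3-bromo-5-methoxy-4-(methoxymethoxy)phenyl](hydroxy)methyl}-4-[3,5-dimethoxy-4-(methoxymethoxy)benzyl]dihydrofuran-2(3H)-one (trans, carbinol epimers) | O=C1OC[C@H](Cc2cc(OC)c(OCOC)c(OC)c2)[C@H]1C(O)c1cc(OC)c(OCOC)c(Br)c1
F2 | step 11 | (2R,3R)-2-{[3-bromo-5-methoxy-4-(methoxymethoxy)phenyl](hydroxy)methyl}-3-[3,5-dimethoxy-4-(methoxymethoxy)benzyl]butane-1,4-diol (carbinol epimers) | OC[C@H](C(O)c1cc(OC)c(OCOC)c(Br)c1)[C@H](CO)Cc1cc(OC)c(OCOC)c(OC)c1
F3 | step 11 | (2S,3R,4R)-2-[3-bromo-5-methoxy-4-(methoxymethoxy)phenyl]-4-[3,5-dimethoxy-4-(methoxymethoxy)benzyl]-3-(hydroxymethyl)tetrahydrofuran | COCOc1c(Br)cc([C@H]2OC[C@H](Cc3cc(OC)c(OCOC)c(OC)c3)[C@@H]2CO)cc1OC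
F4 | step 11 | (2S,3R,4R)-2-(3-bromo-4-hydroxy-5-methoxyphenyl)-4-(4-hydroxy-3,5-dimethoxybenzyl)-3-(hydroxymethyl)tetrahydrofuran | COc1cc([C@H]2OC[C@H](Cc3cc(OC)c(O)c(OC)c3)[C@@H]2CO)cc(Br)c1O
F5 | step 15 | bis(triisopropylsilyl) ether of 18 | COc1cc([C@H]2OC[C@H]3[C@@H]2CO[C@@H]3c2cc(OC)c(O[Si](C(C)C)(C(C)C)C(C)C)c(OC)c2)cc(Br)c1O[Si](C(C)C)(C(C)C)C(C)C
F6 | step 15 | mono(triisopropylsilyl) ether of 18 at the syringol oxygen, bromophenol free | COc1cc([C@H]2OC[C@H]3[C@@H]2CO[C@@H]3c2cc(OC)c(O[Si](C(C)C)(C(C)C)C(C)C)c(OC)c2)cc(Br)c1O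
F7 | step 19 | methyl (2S,3S)-trans-2,3-dihydrobenzofuran-3-carboxylate, the C3 epimer of 27 | COc1cc([C@H]2Oc3c(OC)cc([C@H]4OC[C@H]5[C@@H]4CO[C@@H]5c4cc(OC)c(O[Si](C(C)C)(C(C)C)C(C)C)c(OC)c4)cc3[C@@H]2C(=O)OC)ccc1O[Si](C(C)C)(C(C)C)C(C)C
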